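## Retrosynthetic overview

1. Target ⇐ hydride reduction of an ethyl (E)-enoate that carries two N-acyl sultams (each CH2OH is a latent acyl sultam) ⇐ Wittig C2 extension of a trimer aldehyde.
2. Dioxane ring 2 (on ring B; O3–C8'' and O4–C7'') ⇐ Ag2CO3 oxidative cross-coupling of the ring B catechol of a dimer aldehyde with a caffeoyl sultam monomer: aryloxy radical 8–O coupling, then closure of the quinone methide by the neighbouring OH, as in the presumed biosynthesis.
3. Dioxane ring 1 (on ring A; O4–C8' and O3–C7') ⇐ the same coupling between 3,4-dihydroxybenzaldehyde and the same monomer; the sultam fixes C8, the trans ring closure fixes C7.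
4. Monomer ⇐ Wittig reaction of 3,4-dihydroxybenzaldehyde with the ylide from N-bromoacetyl sultam, without protecting groups.
5. Ring order: dioxane ring 1 first, dioxane ring 2 second; all three benzene rings are bought.

Labels: ring A carries the propenol chain, ring B is the central benzene ring, ring C is the free catechol. C7'/C8'/C9' are the side-chain carbons of the ring B unit (in dioxane ring 1); C7''/C8''/C9'' are those of the ring C unit (in dioxane ring 2).

Assumption: the N-enoyl bornane-10,2-sultam reacts in its s-cis, C=O/SO2-anti conformation on the C8 face remote from the pseudo-axial sulfonyl oxygen; the enantiomer of the sultam in steps 3 and 4 is chosen so that the Si face reacts, giving the configuration drawn.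

## Route

Step 1
Reactants: 1 bornane-10,2-sultam (the enantiomer that furnishes (2S,3R)-10); 2 bromoacetyl bromide
Product: 4 N-(bromoacetyl)bornane-10,2-sultam, via sodium sultamide 3 (not isolated)
Conditions: NaH (1.1 equiv), THF, 0 °C; then 2, 0 °C to rt
Reagents that add atoms: none
Why: N-acylation of a sulfonamide anion by an acid bromide (standard sultam acylation); the acyl bromide reacts far faster than the alkyl bromide and no stereocentre is touched.

Step 2
Reactants: 4 N-(bromoacetyl)bornane-10,2-sultam; 5 3,4-dihydroxybenzaldehyde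
Product: 8 N-[(E)-3-(3,4-dihydroxyphenyl)prop-2-enoyl]bornane-10,2-sultam (monomer), via phosphonium bromide 6 (not isolated), via phosphorus ylide 7 (not isolated)
Conditions: PPh3 (1.05 equiv), MeCN, 40 °C; then Et3N (1.0 equiv), 0 °C; then 5, 70 °C
Reagents that add atoms: none
Why: Wittig olefination: SN2 of PPh3 on the α-bromo imide gives the salt, and its imide-stabilised, non-basic ylide tolerates the free catechol and gives the E-alkene; no stereocentre is formed.

Step 3
Reactants: 5 3,4-dihydroxybenzaldehyde; 8 caffeoyl sultam monomer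
Product: 10 (2S,3R)-3-(3,4-dihydroxyphenyl)-2-(sultam-N-ylcarbonyl)-2,3-dihydro-1,4-benzodioxine-6-carbaldehyde (dimer aldehyde), via quinone methide 9 (not isolated)
Conditions: Ag2CO3 (1.5 equiv), toluene/acetone 2:1, 50 °C, dark, N2; 8 added over 4 h to 5 (3 equiv)
Reagents that add atoms: none
Why: Proposed new method: Ag2CO3 oxidises both phenols to aryloxy radicals; the 4-O radical of 5 (para to CHO, the more acidic OH) bonds to C8 of the radical of 8 on the face left open by the sultam, which sets C8', and the 3-OH then closes quinone methide 9 by 6-exo oxa-Michael addition with aryl and acyl trans, which sets C7'; the closest known reactions are the Ag2CO3 coupling of 3,4-dihydroxybenzaldehyde with coniferyl alcohol to the same benzodioxane regioisomer and the sultam-directed oxidative 8–5' dimerisation of a feruloyl sultam.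

Step 4
Reactants: 10 dimer aldehyde; 8 caffeoyl sultam monomer
Product: 12 bis-sultam trimer aldehyde [dioxane ring 1 (2S,3R); dioxane ring 2 (2R,3S)], via quinone methide 11 (not isolated)
Conditions: Ag2CO3 (1.5 equiv), toluene/acetone 2:1, 50 °C, dark, N2; 8 (1.0 equiv) added over 6 h to 10 (1.5 equiv, excess recovered); silica chromatography, then preparative HPLC
Reagents that add atoms: none
Why: Proposed new method: the same oxidative radical 8–O coupling and quinone methide ring closure on the ring B catechol of 10 (the sultam sets C8'', the trans closure of 11 sets C7''); ring B has no conjugating substituent, so both of its oxygens couple in a ratio near 1:1, as in the closest known reaction (Ag2CO3 coupling of taxifolin with coniferyl alcohol to silybin and isosilybin), and the 3-O–C8''/4-O–C7'' isomer 12 is separated from its regioisomer by chromatography.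

Step 5
Reactants: 12 bis-sultam trimer aldehyde; 13 ethyl (triphenylphosphoranylidene)acetate
Product: 14 ethyl (E)-enoate of the bis-sultam trimer
Conditions: 13 (1.3 equiv), THF, 60 °C
Reagents that add atoms: none
Why: Wittig olefination with a stabilised ylide under neutral conditions gives the E-enoate and leaves the imides, the phenols and all four stereocentres untouched.

Step 6
Reactants: 14 ethyl (E)-enoate of the bis-sultam trimer
Product: 15 (E)-3-{(2R,3R)-3-[(2R,3R)-2-(3,4-dihydroxyphenyl)-3-(hydroxymethyl)-2,3-dihydro-1,4-benzodioxin-6-yl]-2-(hydroxymethyl)-2,3-dihydro-1,4-benzodioxin-6-yl}prop-2-en-1-ol (target)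
Conditions: iBu2AlH (12 equiv), THF/CH2Cl2, −78 to 0 °C; aq. KNaC4H4O6 work-up under argon
Reagents that add atoms: none
Why: Hydride reduction: iBu2AlH reduces the conjugated ester 1,2 to the allylic alcohol and cleaves both N-acyl sultams reductively to CH2OH, the geometry at C8' and C8'' is kept (their descriptors change from S to R only because CH2OH ranks below C7), and the sultam is recovered.

## Compound list

1 | bornane-10,2-sultam [2,10-camphorsultam; one enantiomer, drawn without stereodescriptors throughout]; called "sultam" below | N1C2CC3CCC2(CS1(=O)=O)C3(C)C | starting material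
2 | bromoacetyl bromide | O=C(Br)CBr | starting material
3 | sodium salt of 1 (NaC10H16NO2S) | [Na+].[N-]1C2CC3CCC2(CS1(=O)=O)C3(C)C | intermediate
4 | N-(bromoacetyl)bornane-10,2-sultam | O=C(CBr)N1C2CC3CCC2(CS1(=O)=O)C3(C)C | intermediate
5 | 3,4-dihydroxybenzaldehyde | O=Cc1ccc(O)c(O)c1 | starting material
6 | [2-oxo-2-(sultam-N-yl)ethyl]triphenylphosphonium bromide | [Br-].O=C(C[P+](c1ccccc1)(c1ccccc1)c1ccccc1)N1C2CC3CCC2(CS1(=O)=O)C3(C)C | intermediate
7 | N-[(triphenylphosphoranylidene)acetyl]bornane-10,2-sultam (ylide) | O=C(C=P(c1ccccc1)(c1ccccc1)c1ccccc1)N1C2CC3CCC2(CS1(=O)=O)C3(C)C | intermediate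
8 | N-[(E)-3-(3,4-dihydroxyphenyl)prop-2-enoyl]bornane-10,2-sultam (monomer) | O=C(/C=C/c1ccc(O)c(O)c1)N1C2CC3CCC2(CS1(=O)=O)C3(C)C | intermediate
9 | quinone methide: N-[(2S)-2-(4-formyl-2-hydroxyphenoxy)-3-(3-hydroxy-4-oxocyclohexa-2,5-dien-1-ylidene)propanoyl]bornane-10,2-sultam (exocyclic C=C geometry not defined) | O=Cc1ccc(O[C@@H](C=C2C=CC(=O)C(O)=C2)C(=O)N3C4CC5CCC4(CS3(=O)=O)C5(C)C)c(O)c1 | intermediate
10 | (2S,3R)-3-(3,4-dihydroxyphenyl)-2-(sultam-N-ylcarbonyl)-2,3-dihydro-1,4-benzodioxine-6-carbaldehyde (trans) | O=Cc1ccc2c(c1)O[C@H](c1ccc(O)c(O)c1)[C@@H](C(=O)N3C4CC5CCC4(CS3(=O)=O)C5(C)C)O2 | intermediate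
11 | quinone methide: as 9, but the aryloxy group on the (2S) carbon is 2-hydroxy-5-[(2S,3R)-6-formyl-2-(sultam-N-ylcarbonyl)-2,3-dihydro-1,4-benzodioxin-3-yl]phenoxy (exocyclic C=C geometry not defined) | O=Cc1ccc2c(c1)O[C@H](c1ccc(O)c(c1)O[C@@H](C=C3C=CC(=O)C(O)=C3)C(=O)N3C4CC5CCC4(CS3(=O)=O)C5(C)C)[C@@H](C(=O)N3C4CC5CCC4(CS3(=O)=O)C5(C)C)O2 | intermediate
12 | (2S,3R)-3-[(2R,3S)-2-(3,4-dihydroxyphenyl)-3-(sultam-N-ylcarbonyl)-2,3-dihydro-1,4-benzodioxin-6-yl]-2-(sultam-N-ylcarbonyl)-2,3-dihydro-1,4-benzodioxine-6-carbaldehyde | O=Cc1ccc2c(c1)O[C@H](c1ccc3c(c1)O[C@H](C(=O)N4C5CC6CCC5(CS4(=O)=O)C6(C)C)[C@@H](c1ccc(O)c(O)c1)O3)[C@@H](C(=O)N3C4CC5CCC4(CS3(=O)=O)C5(C)C)O2 | intermediate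
13 | ethyl (triphenylphosphoranylidene)acetate | CCOC(=O)C=P(c1ccccc1)(c1ccccc1)c1ccccc1 | starting material
14 | ethyl (E)-3-{(2S,3R)-3-[(2R,3S)-2-(3,4-dihydroxyphenyl)-3-(sultam-N-ylcarbonyl)-2,3-dihydro-1,4-benzodioxin-6-yl]-2-(sultam-N-ylcarbonyl)-2,3-dihydro-1,4-benzodioxin-6-yl}prop-2-enoate | CCOC(=O)/C=C/c1ccc2c(c1)O[C@H](c1ccc3c(c1)O[C@H](C(=O)N4C5CC6CCC5(CS4(=O)=O)C6(C)C)[C@@H](c1ccc(O)c(O)c1)O3)[C@@H](C(=O)N3C4CC5CCC4(CS3(=O)=O)C5(C)C)O2 | intermediate
15 | (E)-3-{(2R,3R)-3-[(2R,3R)-2-(3,4-dihydroxyphenyl)-3-(hydroxymethyl)-2,3-dihydro-1,4-benzodioxin-6-yl]-2-(hydroxymethyl)-2,3-dihydro-1,4-benzodioxin-6-yl}prop-2-en-1-ol (CNP0261312.2) | OC/C=C/c1ccc2c(c1)O[C@H](c1ccc3c(c1)O[C@H](CO)[C@@H](c1ccc(O)c(O)c1)O3)[C@@H](CO)O2 | target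

## Step count and risks

Total step count: 6. Longest linear sequence: 6 steps (1 → 4 → 8 → 10 → 12 → 14 → 15).

Steps most likely to fail:

**Step 4.** Nothing in ring B tells its two oxygens apart, so at best about half of the coupled material is 12. The monomer can also couple with itself, and the new ring C catechol can couple again.

The fallback differentiates the two ring B oxygens before the coupling. It sets out from 5 and 7 and begins with the two operations of the step 3 fallback below, which give the O-benzyl monomer F1 and the 3-O-benzyl dimer aldehyde F2. The free 4-OH of F2 is capped with MOMCl/iPr2NEt to give the methoxymethyl ether F3. Hydrogenolysis (H2, Pd/C, EtOAc) frees the 3-OH to give the mono-phenol F4. Ag2CO3 coupling of F4 with 8 can then only join the 3-O to C8''. The quinone methide has no neighbouring OH and loses H8'' to give the (Z)-enol ether F5. CF3CO2H in wet CH2Cl2 removes the methoxymethyl group to give the phenol F6. In the same pot F6 closes by acid-catalysed 6-endo oxa-Michael addition of the 4-OH to C7'', with protonation at C8'' controlled by the sultam (the enantiomer giving 8''S) and equilibration to the trans ring. The diastereomer identical with 12 is isolated and the route is rejoined at 12. This assumes that the protonation needs the same sultam enantiomer as the radical coupling, which is unverified.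

**Step 3.** The free-catechol monomer 8 can act as its own catechol partner, and the face selectivity of the sultam in an 8–O coupling is untested.

The fallback sets out from 7 and 5 and uses a C8 donor that cannot form a dioxane with itself. Ylide 7 is heated with commercial 3-benzyloxy-4-hydroxybenzaldehyde to give N-[(E)-3-(3-benzyloxy-4-hydroxyphenyl)prop-2-enoyl]bornane-10,2-sultam F1 (the enantiomer that delivers (2S,3R)-F2). This is the same substrate class as the known feruloyl sultam couplings. F1 is coupled with excess 5 under Ag2CO3 to give the 3-O-benzyl dimer aldehyde F2. Hydrogenolysis (H2, Pd/C, EtOAc) removes the benzyl group and the route is rejoined at 10.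

**Step 6.** Three carbonyl groups must be reduced on a tetraphenol. Risks are 1,4-reduction of the enoate, incomplete cleavage of the hindered imides, and epimerisation at C8' or C8'' through the α-aryloxy aldehydes.

The fallback sets out from 12 and changes both the chain precursor and the hydride. Wittig reaction of 12 with Ph3P=CHCHO gives the (E)-enal F7. LiBH4 in THF/H2O at 0 °C reduces the enal 1,2 and cleaves both N-acyl sultams directly to the primary alcohols, rejoining the route at 15.

## Further compounds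

F1 | step 3 | N-[(E)-3-(3-benzyloxy-4-hydroxyphenyl)prop-2-enoyl]bornane-10,2-sultam | O=C(/C=C/c1ccc(O)c(OCc2ccccc2)c1)N1C2CC3CCC2(CS1(=O)=O)C3(C)C
F2 | step 3 | (2S,3R)-3-(3-benzyloxy-4-hydroxyphenyl)-2-(sultam-N-ylcarbonyl)-2,3-dihydro-1,4-benzodioxine-6-carbaldehyde | O=Cc1ccc2c(c1)O[C@H](c1ccc(O)c(OCc3ccccc3)c1)[C@@H](C(=O)N3C4CC5CCC4(CS3(=O)=O)C5(C)C)O2
F3 | step 4 | (2S,3R)-3-[3-benzyloxy-4-(methoxymethoxy)phenyl]-2-(sultam-N-ylcarbonyl)-2,3-dihydro-1,4-benzodioxine-6-carbaldehyde | O=Cc1ccc2c(c1)O[C@H](c1ccc(OCOC)c(OCc3ccccc3)c1)[C@@H](C(=O)N3C4CC5CCC4(CS3(=O)=O)C5(C)C)O2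
F4 | step 4 | (2S,3R)-3-[3-hydroxy-4-(methoxymethoxy)phenyl]-2-(sultam-N-ylcarbonyl)-2,3-dihydro-1,4-benzodioxine-6-carbaldehyde | O=Cc1ccc2c(c1)O[C@H](c1ccc(OCOC)c(O)c1)[C@@H](C(=O)N3C4CC5CCC4(CS3(=O)=O)C5(C)C)O2
F5 | step 4 | (Z)-enol ether: F4 with its 3-O bonded to C2 of an N-[(Z)-3-(3,4-dihydroxyphenyl)prop-2-enoyl]bornane-10,2-sultam unit | O=Cc1ccc2c(c1)O[C@H](c1ccc(OCOC)c(c1)O/C(=C\c1ccc(O)c(O)c1)C(=O)N3C4CC5CCC4(CS3(=O)=O)C5(C)C)[C@@H](C(=O)N3C4CC5CCC4(CS3(=O)=O)C5(C)C)O2
F6 | step 4 | phenol from F5 (methoxymethyl group removed, 4-OH of ring B free) | O=Cc1ccc2c(c1)O[C@H](c1ccc(O)c(c1)O/C(=C\c1ccc(O)c(O)c1)C(=O)N3C4CC5CCC4(CS3(=O)=O)C5(C)C)[C@@H](C(=O)N3C4CC5CCC4(CS3(=O)=O)C5(C)C)O2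
F7 | step 6 | (E)-3-{(2S,3R)-3-[(2R,3S)-2-(3,4-dihydroxyphenyl)-3-(sultam-N-ylcarbonyl)-2,3-dihydro-1,4-benzodioxin-6-yl]-2-(sultam-N-ylcarbonyl)-2,3-dihydro-1,4-benzodioxin-6-yl}prop-2-enal | O=C/C=C/c1ccc2c(c1)O[C@H](c1ccc3c(c1)O[C@H](C(=O)N4C5CC6CCC5(CS4(=O)=O)C6(C)C)[C@@H](c1ccc(O)c(O)c1)O3)[C@@H](C(=O)N3C4CC5CCC4(CS3(=O)=O)C5(C)C)O2
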